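**Crossover level.** At a substrate level of 7.84 × 10⁻⁴ M, ring closure and dimerisation remove substrate equally. We call this level c×, the crossover concentration: the ring-closure constant over 2 times the dimerisation constant. It is a selectivity factor written as a concentration. With reopening set aside, ring takes the share c×/(c× + a) of the substrate lost at level a.

the same everywhere: substrate 0.020 M

|  | remark | time |
|---|---|---|
| beta | one stirred flow tank at steady state, fed with the mixture as stated, mean residence time 12 h |  |
| gamma | a closed flask charged with all of it at once and left for 12 h | 12 h |

    2 substrate → open dimer (k1 = 0.0245 M⁻¹ s⁻¹)
    substrate ⇌ ring (K2 = 36, k2 = 3.84 × 10⁻⁵ s⁻¹)

- the set-up with the highest amount of ring at the outlet or at the end, in percent of the substrate put in ("none" if the first two lie within 2 percentage points) (beta / gamma / none)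
- amount of ring at the outlet or at the end, in percent of the substrate put in, beta
- amount of ring at the outlet or at the end, in percent of the substrate put in, gamma

- a species is counted by the substrate in it: one open dimer counts as two
- two of one species on the left: rate k times its square, two consumed each time
- the stated concentrations are those of everything mixed, before any reaction; amounts are the same in each set-up
- run time (gamma): 12 h

**Time ladder.** At the feed level, dimerisation by itself has a first half-life of 0.283 h, and forward ring closure has one of 5.01 h. The stay in tank beta and the time in flask gamma are both 12 h, and reopening by itself has a half-life of 181 h, so in this reckoning we drop reopening. The closed flask gamma starts far above c×, so ring's share of the substrate lost at its start is 3.77%.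

**Fraction left.** In tank beta, feed minus outlet equals what both steps remove in one residence time. That leaves a fraction 12.5% of the substrate, and ring, the closure constant times the stay times that fraction, comes to 20.8%. In flask gamma, with C the charge, a/(a + c×) decays exponentially with the closure constant, from 0.962 to 0.183, leaving 0.879% of the substrate. Summing the share gives (c×/C) ln[(C + c×)/(a + c×)], or 12.1%. We therefore expect more ring from tank beta than from flask gamma.

**Forecast, result.** The forecast names beta, with 20% (19.5% to 20.5%) and 11.9% (11.5% to 12.3%), on the ground that “the low substrate level in a stirred tank favours first-order ring closure”, and both figures stand below ours. The simulation gives beta, with 20.0% in tank beta and 11.7% in flask gamma. With reopening struck out, as we reckoned, they give 20.8% and 12.1%.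

**Main reason.** The loss of substrate to open dimer puts tank beta ahead: with that step left out, ring reaches 61.3% there and 79.6% in flask gamma. At the tank's level of 0.00252 M, with reopening set aside, c× gives ring a share of 23.7% of the substrate lost, more than the 12.8% that the share, summed down to zero substrate, gives for the whole charge of flask gamma. Left 120 h, flask gamma stands at 11.9% ring, so the time allowed makes no difference to its place below the 20.0% of tank beta.

The rate constants stand for no real mixture; no experiment stands behind them.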